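The unit for these flasks is a time: the half-life of E once formed, by which every E peak ages.

| flask | G | X | Z | remark | time |
|---|---|---|---|---|---|
| alpha | 10 mM | 9 mM | 3 mM | run made earlier |  |
| beta | 10 mM | 13 mM | 3 mM | run made earlier |  |
| delta | 10 mM | 20 mM | 3 mM | run made earlier |  |
| gamma | 10 mM | 9 mM | 4.5 mM | run made earlier |  |
| Tuesday's | 10 mM | 9.00 mM | 3.00 mM | a single well-mixed tank run continuously and read at steady state, 2.0 h in it on average |  |
| Monday's | 10 mM | 9.00 mM | 3.00 mM | everything together in a closed stirred flask, run for 2.0 h | 2.0 h |
| Sunday's | 10 mM | 9.00 mM | 3.00 mM | plug flow through a tube for 2.0 h, no back-mixing | 2.0 h |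
| Thursday's | 10 mM (fed, over 1.60 h) | 9.00 mM | 3.00 mM | a stirred flask in which G is dosed at a steady rate over 1.60 h without added volume, worked up at 2.0 h | 2.0 h |

- alpha (time / min: E / %, Q / %): 20.0: 28.4, 2.0; 40.0: 32.8, 5.4; 60.0: 29.4, 8.5; 80.0: 25.2, 10.9; 90.0: 23.1, 14.4; 120: 15.7, 16.6
- beta (time / h: E / %, Q / %): 0.200: 32.1, 2.6; 0.333: 37.6, 2.9; 0.500: 41.5, 6.1; 0.833: 40.1, 7.5; 1.33: 30.2, 14.4; 2.50: 13.6, 23.8
- delta (time / h: E / %, Q / %): 0.200: 42.3, 0.9; 0.333: 48.8, 0.9; 0.500: 52.4, 7.3; 0.833: 45.5, 11.7; 1.33: 32.5, 19.7; 2.50: 10.0, 27.7
- gamma (time / h: E / %, Q / %): 0.200: 21.3, 1.4; 0.667: 33.5, 5.2; 1.00: 31.2, 9.9; 1.50: 24.6, 12.2; 2.50: 12.8, 18.1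

(scatter of a reading: 1 percentage point)

- the stated concentrations are those of everything mixed, before any reaction; amounts are the same in each set-up
- the feed brings no volume worth counting
- the earlier runs were made in a closed, stirred flask

1. the set-up with the highest amount of E at the outlet or at the end, in percent of the G put in ("none" if the first two lie within 2 percentage points) (Tuesday's / Monday's / Sunday's / Thursday's / none)
2. amount of E at the outlet or at the end, in percent of the G put in, Tuesday's
3. amount of E at the outlet or at the end, in percent of the G put in, Monday's
4. amount of E at the outlet or at the end, in percent of the G put in, Sunday's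
5. amount of E at the outlet or at the end, in percent of the G put in, Thursday's

Late in the delta run, with [X] at twice the G charge, E falls from 32.5% at 1.33 h to 10.0% at 2.50 h. These readings give a loss constant of 1.01 h⁻¹, and so a half-life of E of 0.688 h. Fresh E still arriving can only lengthen this reading. E at the end is therefore the G turned over, times the share of E that survives its age.

Monday's and Sunday's age every volume alike, and the alpha run is the same charge, so its reading of 15.7% at 120 min stands for both. Tuesday's tank, with 2.0 h on average, keeps 33.2% of the E it forms at this half-life. It would equal the alpha reading on a turnover of 47.3% of G, but that figure is reckoned back from the reading and is not a turnover read from any run, so the reckoning here takes Tuesday's as near that reading and no closer.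

Two extremes bracket Thursday's. If dosing changed nothing, E would stay at the alpha reading. If each G reacted on entry, ages would spread evenly over the feed and 33.2% of the E formed would survive. X, the limiting reagent at 0.900 equivalents, caps that at 29.9%. The half-life is shorter than the dosing time 1.60 h, so late doses count for more than early ones, but G that lags the feed is not yet E. The real flask lies between, and the midpoint is 22.8%, a gap of 7.1 percentage points over the alpha reading against a margin of 2 points.

The forecast names Thursday's, with 28% there (24% to 36%), above this midpoint, 16% for Monday's, 16% for Sunday's and 19% for Tuesday's, saying “late dosing leaves E younger”.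

The flasks give 17.3% for Tuesday's, 17.1% for Monday's, 17.1% for Sunday's and 25.2% for Thursday's, so Thursday's leads.

    G + X → E (k = 0.0518 M⁻¹ s⁻¹)
    E → Q (k = 9.21 × 10⁻⁵ s⁻¹)
    E + Z → D (k = 0.00177 M⁻¹ s⁻¹)
    E → L (k = 2.13 × 10⁻⁴ s⁻¹)

By the step to L, E has a half-life of 0.90 h, shorter than the 36 h of the step to D in Monday's. In Thursday's at 2.00 h, L takes E 2.3 times as fast as Q does. Thursday's has half of the turnover of G and X to E done by 1.07 h, a median age of 0.932 h at the end, and the half-life read from the delta run, itself a lengthened reading, turns that age into an estimated survival of 0.391. On the 61.8% of G turned over, that estimate gives 24.2%. Carried unchanged to the same flask with 15 mM of X, where 81.7% of G is turned over, the estimate gives 31.9%, and that flask holds 32.8%.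

The readings are simulated for an exercise; noise was put on by code.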